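The route rests on disconnecting the C3–C4 bond of the quinone ring (ring B). There C3 holds the alkyl chain and is bonded on one side to the hydroxylated C2 and on the other to C4, a carbonyl carbon attached directly to the benzo ring (ring A); such a bond arises when an enolate carbon acylates an ortho ester. In one operation methoxide opens an enol lactone and the freed 1,2-diketone enolate recloses on the new methyl ester, which builds ring B directly at the hydroxyquinone oxidation state. The precursor is a 3-alkylidene-isochroman-1,4-dione carrying the silyl-protected neopentyl chain, made by Knoevenagel condensation. The (R)-linalool-derived acid is esterified on last.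

Key step: step 5

Assumption: commercial (R)-(−)-linalool of high enantiomeric purity is used. Its tertiary carbinol is the only stereocentre of the target and no step makes or breaks a bond at that carbon, so the target should have the enantiomeric purity of the linalool. Quinone positions are numbered so that C2 bears the hydroxyl and C3 the alkyl chain.

Step 1
Reactants: 1 2-acetylbenzoic acid
Product: 3 isochroman-1,4-dione, via 2-(bromoacetyl)benzoic acid 2 (not isolated)
Conditions: Br2 (1 equiv), cat. HBr, AcOH, 25 °C; evaporate; NaHCO3, DMF, 25 °C
Reagents that add atoms: none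
Why: Acid-catalysed α-bromination of the aryl methyl ketone through its enol should stop at the monobromide 2, and once the acid is neutralised the ortho carboxylate displaces the bromide of this phenacyl-type halide in a 6-exo-tet O-alkylation (phenacyl ester formation) that closes the lactone ring.

Step 2
Reactants: 4 2,2-dimethylpent-4-en-1-ol
Product: 5 tert-butyl[(2,2-dimethylpent-4-en-1-yl)oxy]dimethylsilane
Conditions: TBSCl, imidazole, DMF, 25 °C
Reagents that add atoms: tert-butyldimethylsilyl chloride, CC(C)(C)[Si](C)(C)Cl
Why: Imidazole-promoted silylation (Corey protocol) of a primary hydroxyl is routine even next to a quaternary carbon, and the resulting ether withstands ozone, amine catalysis and methoxide.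

Step 3
Reactants: 5 tert-butyl[(2,2-dimethylpent-4-en-1-yl)oxy]dimethylsilane
Product: 7 4-(tert-butyldimethylsilyloxy)-3,3-dimethylbutanal, via 1,2,4-trioxolane 6 (not isolated)
Conditions: O3, CH2Cl2, −78 °C; then PPh3, −78 → 25 °C
Reagents that add atoms: ozone, [O-][O+]=O
Why: Ozonolysis by the Criegee mechanism cleaves the only C=C bond to the secondary ozonide 6, which PPh3 reduces to the aldehyde and formaldehyde, and the product cannot eliminate the silyloxy group because its β-carbon is quaternary.

Step 4
Reactants: 3 isochroman-1,4-dione; 7 4-(tert-butyldimethylsilyloxy)-3,3-dimethylbutanal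
Product: 8 (Z)-3-[4-(tert-butyldimethylsilyloxy)-3,3-dimethylbutylidene]isochroman-1,4-dione
Conditions: piperidinium acetate (10 mol %), molecular sieves 4 Å, toluene, 50 °C
Reagents that add atoms: none
Why: Knoevenagel condensation, in which the C3 methylene of 3 is acidified by the C4 ketone and the ring oxygen so that the amine salt catalyses addition to the aldehyde (itself slow to self-condense beside its quaternary carbon) and loss of water to the conjugated alkylidene, expected as the Z isomer with the chain syn to the ring oxygen, although the geometry has no bearing on the next step.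

Step 5
Reactants: 8 (Z)-3-[4-(tert-butyldimethylsilyloxy)-3,3-dimethylbutylidene]isochroman-1,4-dione
Product: 10 2-hydroxy-3-[3-(tert-butyldimethylsilyloxy)-2,2-dimethylpropyl]-1,4-naphthoquinone, via ring-opened diketo ester enolate 9 (not isolated)
Conditions: NaOMe (3 equiv), dry MeOH, 0 → 25 °C; then cold 1 M HCl
Reagents that add atoms: none
Why: Methoxide adds to the C1 lactone carbonyl of 8 and expels the enol oxygen, which leaves a methyl benzoate ortho to the enolate of an aryl 1,2-diketone (9); the enolate carbon, formerly the alkylidene CH, then attacks the ester carbonyl and methoxide departs, creating the C3–C4 bond of the quinone. The closest known reaction type is the base-induced conversion of 3-alkylidene-isochroman-1,4-diones into 3-alkyl-2-hydroxy-1,4-naphthoquinones, a lactone opening followed by Dieckmann condensation and a relative of the alkylidenephthalide-to-indane-1,3-dione rearrangement. Ring B closes in the 6-(enolendo)-exo-trig mode, because both carbons of the enolate C=C (the future C2 and C3) lie inside the new six-membered ring while the ester C=O is exocyclic, and this mode is favoured. No stereocentre is formed, and the Z geometry of 8 is erased in the enolate. The cyclised triketone is only the keto tautomer of 10 and is deprotonated at once to the hydroxyquinone anion, a thermodynamic sink that pulls the preceding equilibria forward and means that no oxidation step is needed. The selectivity needed is C-acylation ahead of diketone cleavage, benzilic-type rearrangement or ester saponification, and it is secured by the ortho ester (six-membered transition state), by water-free NaOMe, and by a side chain whose silyl ether and quaternary carbon offer methoxide nothing to attack.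

Step 6
Reactants: 10 2-hydroxy-3-[3-(tert-butyldimethylsilyloxy)-2,2-dimethylpropyl]-1,4-naphthoquinone
Product: 11 2-hydroxy-3-(3-hydroxy-2,2-dimethylpropyl)-1,4-naphthoquinone
Conditions: HF·pyridine, THF, 0 → 25 °C
Reagents that add atoms: none
Why: Fluoride-driven cleavage of the primary silyl ether (Si–F bond formation) in buffered HF·pyridine at or below room temperature is mild enough that the hydroxyquinone should not condense with the new alcohol to a pyran, and nothing else in 10 is labile to fluoride or weak acid.

Step 7
Reactants: 12 (R)-linalool
Product: 13 (2E,6R)-6-hydroxy-2,6-dimethylocta-2,7-dienal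
Conditions: SeO2 (1.2 equiv), dioxane/EtOH 9:1, 80 °C
Reagents that add atoms: selenium dioxide SeO2, O=[Se]=O
Why: Riley allylic oxidation (ene reaction, then [2,3]-sigmatropic shift) attacks the more substituted end of the trisubstituted alkene at the methyl group trans to the chain and carries it on to the E enal, while the vinyl carbinol has no allylic C–H bond, so the (R) centre is left untouched.

Step 8
Reactants: 13 (2E,6R)-6-hydroxy-2,6-dimethylocta-2,7-dienal
Product: 14 (2E,6R)-6-hydroxy-2,6-dimethylocta-2,7-dienoic acid
Conditions: NaClO2, NaH2PO4, 2-methylbut-2-ene, t-BuOH/H2O, 0 → 25 °C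
Reagents that add atoms: sodium chlorite NaClO2, [Na+].[O-]Cl=O
Why: Pinnick (Lindgren) oxidation with buffered chlorous acid converts the enal into the acid without moving or isomerising the E double bond, and the excess 2-methylbut-2-ene traps the HOCl by-product before it can add to the vinyl group.

Step 9
Reactants: 11 2-hydroxy-3-(3-hydroxy-2,2-dimethylpropyl)-1,4-naphthoquinone; 14 (2E,6R)-6-hydroxy-2,6-dimethylocta-2,7-dienoic acid
Product: 15 rhinacanthin H, 3-(3-hydroxy-1,4-dioxo-1,4-dihydronaphthalen-2-yl)-2,2-dimethylpropyl (2E,6R)-6-hydroxy-2,6-dimethylocta-2,7-dienoate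
Conditions: DCC, DMAP (1.5 equiv), CH2Cl2, 0 → 25 °C
Reagents that add atoms: none
Why: Steglich esterification, in which DCC activates 14 and DMAP passes the acyl group as an acylpyridinium ion to the primary neopentyl hydroxyl of 11, the only unhindered neutral nucleophile present, since the tertiary allylic carbinol is too crowded to compete and an acyl group that lands on the acidic quinone oxygen gives an activated enol ester that DMAP feeds back into the same pool, so the (R) centre and the E alkene should arrive in 15 unchanged.

Compound list
1 | 2-acetylbenzoic acid | CC(=O)c1ccccc1C(=O)O | starting material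
2 | 2-(bromoacetyl)benzoic acid | O=C(CBr)c1ccccc1C(=O)O | intermediate (not isolated)
3 | isochroman-1,4-dione (1H-2-benzopyran-1,4(3H)-dione) | O=C1OCC(=O)c2ccccc12 | intermediate
4 | 2,2-dimethylpent-4-en-1-ol | C=CCC(C)(C)CO | starting material
5 | tert-butyl[(2,2-dimethylpent-4-en-1-yl)oxy]dimethylsilane | C=CCC(C)(C)CO[Si](C)(C)C(C)(C)C | intermediate
6 | 3-[3-(tert-butyldimethylsilyloxy)-2,2-dimethylpropyl]-1,2,4-trioxolane (secondary ozonide) | CC(C)(C)[Si](C)(C)OCC(C)(C)CC1OCOO1 | intermediate (not isolated)
7 | 4-(tert-butyldimethylsilyloxy)-3,3-dimethylbutanal | O=CCC(C)(C)CO[Si](C)(C)C(C)(C)C | intermediate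
8 | (Z)-3-[4-(tert-butyldimethylsilyloxy)-3,3-dimethylbutylidene]isochroman-1,4-dione | O=C1O/C(=C\CC(C)(C)CO[Si](C)(C)C(C)(C)C)C(=O)c2ccccc12 | intermediate
9 | methyl 2-[6-(tert-butyldimethylsilyloxy)-5,5-dimethyl-2-oxohexanoyl]benzoate, present as its sodium enolate | COC(=O)c1ccccc1C(=O)C(=O)CCC(C)(C)CO[Si](C)(C)C(C)(C)C | intermediate (not isolated)
10 | 2-hydroxy-3-[3-(tert-butyldimethylsilyloxy)-2,2-dimethylpropyl]-1,4-naphthoquinone | CC(C)(C)[Si](C)(C)OCC(C)(C)CC1=C(O)C(=O)c2ccccc2C1=O | intermediate
11 | 2-hydroxy-3-(3-hydroxy-2,2-dimethylpropyl)-1,4-naphthoquinone | OCC(C)(C)CC1=C(O)C(=O)c2ccccc2C1=O | intermediate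
12 | (R)-linalool, (3R)-3,7-dimethylocta-1,6-dien-3-ol | C=C[C@](C)(O)CCC=C(C)C | starting material
13 | (2E,6R)-6-hydroxy-2,6-dimethylocta-2,7-dienal | C=C[C@](C)(O)CC/C=C(\C)C=O | intermediate
14 | (2E,6R)-6-hydroxy-2,6-dimethylocta-2,7-dienoic acid | C=C[C@](C)(O)CC/C=C(\C)C(=O)O | intermediate
15 | rhinacanthin H, 3-(3-hydroxy-1,4-dioxo-1,4-dihydronaphthalen-2-yl)-2,2-dimethylpropyl (2E,6R)-6-hydroxy-2,6-dimethylocta-2,7-dienoate | C=C[C@](C)(O)CC/C=C(\C)C(=O)OCC(C)(C)CC1=C(O)C(=O)c2ccccc2C1=O | target

Total step count: 9
Longest linear sequence: 6 steps (steps 2, 3, 4, 5, 6 and 9, counted from 4)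

Steps most likely to fail

Step 5. The diketone enolate may be diverted before it closes: methoxide can cleave the 1,2-diketone, a benzilic-type 1,2-shift can occur, or traces of water can saponify the methyl ester, so that ring B never forms. The fallback sets out from 4 and comes back at 11. It does not build ring B but attaches the side chain to a preformed hydroxyquinone by radical alkylation. Alcohol 4 is acetylated (Ac2O, pyridine, cat. DMAP) to 2,2-dimethylpent-4-en-1-yl acetate F1, whose terminal alkene is cleaved (cat. RuCl3, NaIO4, MeCN/EtOAc/H2O) to 4-acetoxy-3,3-dimethylbutanoic acid F2. Oxidative decarboxylation of F2 (cat. AgNO3, (NH4)2S2O8, MeCN/H2O, 65 °C) in the presence of commercial 2-hydroxy-1,4-naphthoquinone should add the primary radical to the unsubstituted C3 (Kochi–Anderson alkylation of a quinone) and give 3-(3-hydroxy-1,4-dioxo-1,4-dihydronaphthalen-2-yl)-2,2-dimethylpropyl acetate F3. K2CO3 in MeOH then removes the acetate and gives 11. The acetate is used in this branch because a silyl ether would not survive the acidic persulfate medium.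

Step 4. Self-condensation of 3 at its activated methylene, amine attack on the enol lactone of the product, or drift of the new double bond out of conjugation may erode the condensation. The fallback sets out from 3 and 7 and comes back at 8. It separates carbon–carbon bond formation from dehydration. The titanium enolate of 3 (TiCl4, i-Pr2NEt, CH2Cl2, −78 °C) is added to 7 in a directed aldol reaction to give 3-[4-(tert-butyldimethylsilyloxy)-1-hydroxy-3,3-dimethylbutyl]isochroman-1,4-dione F4 as a diastereomer mixture of no consequence. MsCl and Et3N (CH2Cl2, 0 °C) convert it into 4-(tert-butyldimethylsilyloxy)-1-(1,4-dioxoisochroman-3-yl)-3,3-dimethylbutyl methanesulfonate F5, which should lose methanesulfonic acid under the same base (E1cB elimination) to give 8.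

Step 9. Acyl transfer to the hindered neopentyl oxygen may be slow enough that the activated acid rearranges to an N-acylurea, or that acylation of the quinone oxygen or of the tertiary carbinol of a second acid molecule takes over. The fallback sets out from 11 and 12 and comes back at 15. It attaches a small, hydroxyl-free acyl unit first and builds the enoate afterwards. Alcohol 11 is esterified (DCC, DMAP, CH2Cl2) with commercial 2-(diethoxyphosphoryl)propanoic acid, used in excess, and a brief NaHCO3/aqueous MeOH treatment cleaves any enol ester on the quinone oxygen. This gives 3-(3-hydroxy-1,4-dioxo-1,4-dihydronaphthalen-2-yl)-2,2-dimethylpropyl 2-(diethoxyphosphoryl)propanoate F6. Selective ozonolysis of the electron-rich trisubstituted alkene of 12 (1 equiv O3, CH2Cl2/MeOH, −78 °C; then Me2S) gives (5R)-5-ethenyl-5-methyloxolan-2-ol F7, the lactol of (R)-4-hydroxy-4-methylhex-5-enal. Horner–Wadsworth–Emmons olefination of F7 with F6 (LiCl, DBU, MeCN, with one extra equivalent of DBU for the acidic quinone hydroxyl) should give the E trisubstituted enoate 15.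

Further compounds
F1 | step 5 | 2,2-dimethylpent-4-en-1-yl acetate | C=CCC(C)(C)COC(C)=O
F2 | step 5 | 4-acetoxy-3,3-dimethylbutanoic acid | CC(=O)OCC(C)(C)CC(=O)O
F3 | step 5 | 3-(3-hydroxy-1,4-dioxo-1,4-dihydronaphthalen-2-yl)-2,2-dimethylpropyl acetate | CC(=O)OCC(C)(C)CC1=C(O)C(=O)c2ccccc2C1=O
F4 | step 4 | 3-[4-(tert-butyldimethylsilyloxy)-1-hydroxy-3,3-dimethylbutyl]isochroman-1,4-dione (diastereomer mixture) | OC(CC(C)(C)CO[Si](C)(C)C(C)(C)C)C1OC(=O)c2ccccc2C1=O
F5 | step 4 | 4-(tert-butyldimethylsilyloxy)-1-(1,4-dioxoisochroman-3-yl)-3,3-dimethylbutyl methanesulfonate (diastereomer mixture) | CS(=O)(=O)OC(CC(C)(C)CO[Si](C)(C)C(C)(C)C)C1OC(=O)c2ccccc2C1=O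
F6 | step 9 | 3-(3-hydroxy-1,4-dioxo-1,4-dihydronaphthalen-2-yl)-2,2-dimethylpropyl 2-(diethoxyphosphoryl)propanoate | CCOP(=O)(OCC)C(C)C(=O)OCC(C)(C)CC1=C(O)C(=O)c2ccccc2C1=O
F7 | step 9 | (5R)-5-ethenyl-5-methyloxolan-2-ol (anomer mixture) | C=C[C@](C)(O1)CCC1O
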